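**Retrosynthetic overview**
1. Target 8 ⇒ 7 ⇒ 6: the enone is unmasked from a silyl dienol ether, and the γ-lactone C–O bond is opened to a cis-γ-hydroxy ester.
2. 6 ⇒ 5: the carbinol comes from 1,2-reduction of a 6,6-disubstituted cyclohexa-2,4-dienone.
3. 5 ⇒ 4 + 3: C–C disconnection at the quaternary carbon, i.e. dearomatising ipso-farnesylation of a homogentisate phenolate, the chemical counterpart of prenyl transfer to homogentisate.
4. 4 ⇒ 2 ⇒ 1: the phenolate is released from homogentisic acid γ-lactone, in which one hydroquinone oxygen is already differentiated.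
5. Ring order: the six-membered ring is the dearomatised arene of 1 and is never constructed; the γ-lactone is closed last by reduction then lactonisation. C7a is set by the reduction catalyst, and C3a by selection, because only (S)-5 gives an alcohol that can lactonise.

Notation: farnesyl = (2E,6E)-3,7,11-trimethyldodeca-2,6,10-trien-1-yl; TIPS = triisopropylsilyl.

Assumption: 1 and 3 (as the pure 2E,6E isomer) are bought from catalogue suppliers.

**Step 1**
Reactants: 1 homogentisic acid γ-lactone (5-hydroxy-1-benzofuran-2(3H)-one)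
Product: 2 5-[(triisopropylsilyl)oxy]-1-benzofuran-2(3H)-one
Conditions: TIPSCl (1.1 equiv), imidazole (2.2 equiv), DMF, 0 → 23 °C, 2 h
Reagents that add atoms: triisopropylsilyl chloride, CC(C)[Si](Cl)(C(C)C)C(C)C
Why: Silyl ether formation: the second hydroquinone oxygen of 1 is locked in the lactone, so the only free phenol is silylated chemoselectively (imidazole is too weak to enolise the lactone), and the bulky TIPS ether survives one equivalent of methoxide and later becomes the masked ketone.

**Step 2**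
Reactants: 2 5-[(triisopropylsilyl)oxy]-1-benzofuran-2(3H)-one; 3 (2E,6E)-farnesyl bromide
Product: 5 rac-methyl 2-{2-oxo-5-[(triisopropylsilyl)oxy]-1-farnesylcyclohexa-3,5-dien-1-yl}acetate, via sodium phenolate 4 (not isolated)
Conditions: NaOMe (1.00 equiv, 0.5 M in MeOH), THF, −20 °C, 10 min; evaporate, azeotrope with PhMe; then 3 (1.1 equiv), PhMe (0.1 M), 0 → 23 °C, 16 h, Ar, dark
Reagents that add atoms: sodium methoxide, C[O-].[Na+]
Why: Proposed new method: a sodium phenolate in toluene is a contact ion pair that is C-alkylated at an ortho carbon through a six-membered transition state in which Na+ bridges the phenolate oxygen and the departing bromide, and here Na+ is also chelated by the ester carbonyl of the arm on C1, so the allyl carbon should be delivered to that substituted ortho carbon rather than to the free ortho CH or to oxygen, giving the dearomatised dienone with the quaternary stereocentre as a racemate and with the 2E geometry retained (SN2 at the primary carbon); closest known reaction type: ortho-C-allylation of sodium phenolates in non-polar solvent, which converts 2,6-disubstituted phenols into 6-allylcyclohexa-2,4-dienones (alkylative dearomatisation).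

**Step 3**
Reactants: 5 rac-methyl 2-{2-oxo-5-[(triisopropylsilyl)oxy]-1-farnesylcyclohexa-3,5-dien-1-yl}acetate
Product: 8 (3aR,7aR)-3a-farnesyl-3,3a,4,7a-tetrahydro-1-benzofuran-2,5-dione, via cis-hydroxy ester 6 (not isolated), via silyl dienol ether lactone 7 (not isolated)
Conditions: (S)-1-methyl-3,3-diphenyltetrahydro-1H,3H-pyrrolo[1,2-c][1,3,2]oxazaborole (0.3 equiv), catecholborane (1.6 equiv), PhMe, −78 °C, 16 h; MeOH, −78 → 0 °C; then 2 M aq HCl/THF (1:4), 23 °C, 3 h
Reagents that add atoms: none
Why: Corey–Bakshi–Shibata reduction followed by acid-catalysed lactonisation and silyl enol ether hydrolysis: the oxazaborolidine binds the carbonyl on the side of the small cis-CH= group (the quaternary carbon is the large group) and delivers hydride 1,2 to one face whatever the configuration at C1, fixing the carbinol as R (future C7a); only the alcohol from (S)-5 has OH cis to the acetate arm and closes the cis-fused γ-lactone (which selects 3aR), C-protonation of the silyl dienol ether next to the quaternary carbon unveils the enone, and the trans-alcohol from (R)-5 stays an open hydroxy ester that is removed by chromatography.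

**Compound list**
1 | homogentisic acid γ-lactone (5-hydroxy-1-benzofuran-2(3H)-one) | O=C1Cc2cc(O)ccc2O1 | starting material
2 | 5-[(triisopropylsilyl)oxy]-1-benzofuran-2(3H)-one | O=C1Cc2cc(O[Si](C(C)C)(C(C)C)C(C)C)ccc2O1 | intermediate
3 | (2E,6E)-farnesyl bromide ((2E,6E)-1-bromo-3,7,11-trimethyldodeca-2,6,10-triene) | CC(C)=CCC/C(C)=C/CC/C(C)=C/CBr | starting material
4 | sodium 2-(2-methoxy-2-oxoethyl)-4-[(triisopropylsilyl)oxy]phenolate | [Na+].COC(=O)Cc1cc(O[Si](C(C)C)(C(C)C)C(C)C)ccc1[O-] | intermediate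
5 | rac-methyl 2-{2-oxo-5-[(triisopropylsilyl)oxy]-1-[(2E,6E)-3,7,11-trimethyldodeca-2,6,10-trien-1-yl]cyclohexa-3,5-dien-1-yl}acetate | CC(C)=CCC/C(C)=C/CC/C(C)=C/CC1(CC(=O)OC)C=C(O[Si](C(C)C)(C(C)C)C(C)C)C=CC1=O | intermediate
6 | methyl 2-{(1S,2R)-2-hydroxy-5-[(triisopropylsilyl)oxy]-1-[(2E,6E)-3,7,11-trimethyldodeca-2,6,10-trien-1-yl]cyclohexa-3,5-dien-1-yl}acetate (OH cis to the acetate arm) | CC(C)=CCC/C(C)=C/CC/C(C)=C/C[C@]1(CC(=O)OC)C=C(O[Si](C(C)C)(C(C)C)C(C)C)C=C[C@H]1O | intermediate
7 | (3aS,7aR)-5-[(triisopropylsilyl)oxy]-3a-[(2E,6E)-3,7,11-trimethyldodeca-2,6,10-trien-1-yl]-3a,7a-dihydro-1-benzofuran-2(3H)-one (cis-fused) | CC(C)=CCC/C(C)=C/CC/C(C)=C/C[C@]12C=C(O[Si](C(C)C)(C(C)C)C(C)C)C=C[C@H]1OC(=O)C2 | intermediate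
8 | (3aR,7aR)-3a-[(2E,6E)-3,7,11-trimethyldodeca-2,6,10-trien-1-yl]-3,3a,4,7a-tetrahydro-1-benzofuran-2,5-dione (cis-fused) | CC(C)=CCC/C(C)=C/CC/C(C)=C/C[C@]12CC(=O)C=C[C@H]1OC(=O)C2 | target

**Step count**
Total steps: 3. Longest linear sequence: 3 (1 → 2 → 5 → 8).

**Steps most likely to fail, with fallbacks**

Step 2 (highest risk). The ipso-selectivity is a prediction. Competing paths are O-farnesylation, C-alkylation at the free ortho CH (which re-aromatises), and re-closure of 4 to the lactone enolate followed by alkylation α to the carbonyl. The theoretical yield of 8 from racemic 5 is in any case capped at 50 %. Fallback, from 4 back to 5: block the free ortho position. Phenolate 4 is brominated with NBS (THF, −78 °C, aq NH4Cl work-up) to give methyl 2-{3-bromo-2-hydroxy-5-[(triisopropylsilyl)oxy]phenyl}acetate F3. NaH in PhMe gives its sodium salt F4 in the flask, which 3 can C-alkylate only at the carbon bearing the acetate arm, giving rac-methyl 2-{3-bromo-2-oxo-5-[(triisopropylsilyl)oxy]-1-farnesylcyclohexa-3,5-dien-1-yl}acetate F5. The vinylic bromine is then removed by formate hydrogenolysis (Pd(OAc)2, PPh3, HCO2H, Et3N, DMF, ≤ 40 °C, kept mild because zerovalent palladium could also ionise the allyl–C1 bond) to return 5.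

Step 3. The ee of 8 equals the facial fidelity of the oxazaborolidine on this unusual dienone, so a polish on a chiral phase may be needed. If the large/small assignment is reversed, the enantiomeric catalyst is used. Dienol 6 is acid-sensitive before the enol ether is cleaved. Fallback, from 5 back to 6: resolve first, then reduce without a chiral catalyst. Preparative chromatography of 5 on amylose tris(3,5-dimethylphenylcarbamate) gives methyl 2-{(1S)-2-oxo-5-[(triisopropylsilyl)oxy]-1-farnesylcyclohexa-3,5-dien-1-yl}acetate F6. Reduction with NaBH4/CeCl3·7H2O (MeOH, −78 °C) gives 6 together with its carbinol epimer, methyl 2-{(1S,2S)-2-hydroxy-5-[(triisopropylsilyl)oxy]-1-farnesylcyclohexa-3,5-dien-1-yl}acetate F7. The acid treatment of step 3 then takes 6 through 7 to 8, while F7 cannot lactonise and ends as methyl 2-{(1R,2S)-2-hydroxy-5-oxo-1-farnesylcyclohex-3-en-1-yl}acetate F8, which is removed by chromatography. Enantiopurity then rests on the separation, and hydride face selectivity only costs yield.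

Step 1. Imidazole may open the aryl lactone, or some C-silylation may occur. Fallback, from 1 back to 4: open first, then silylate. Methanolysis of 1 (MeOH, cat. H2SO4, 23 °C) gives methyl 2-(2,5-dihydroxyphenyl)acetate F1. Site-selective silylation of the unhindered, non-hydrogen-bonded 5-OH (TIPSCl, imidazole, CH2Cl2, −20 °C) gives methyl 2-{2-hydroxy-5-[(triisopropylsilyl)oxy]phenyl}acetate F2. NaH in PhMe converts F2 directly into phenolate 4.

**Further compounds**
F1 | step 1 | methyl 2-(2,5-dihydroxyphenyl)acetate | COC(=O)Cc1cc(O)ccc1O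
F2 | step 1 | methyl 2-{2-hydroxy-5-[(triisopropylsilyl)oxy]phenyl}acetate | COC(=O)Cc1cc(O[Si](C(C)C)(C(C)C)C(C)C)ccc1O
F3 | step 2 | methyl 2-{3-bromo-2-hydroxy-5-[(triisopropylsilyl)oxy]phenyl}acetate | COC(=O)Cc1cc(O[Si](C(C)C)(C(C)C)C(C)C)cc(Br)c1O
F4 | step 2 | sodium 2-bromo-6-(2-methoxy-2-oxoethyl)-4-[(triisopropylsilyl)oxy]phenolate | [Na+].COC(=O)Cc1cc(O[Si](C(C)C)(C(C)C)C(C)C)cc(Br)c1[O-]
F5 | step 2 | rac-methyl 2-{3-bromo-2-oxo-5-[(triisopropylsilyl)oxy]-1-[(2E,6E)-3,7,11-trimethyldodeca-2,6,10-trien-1-yl]cyclohexa-3,5-dien-1-yl}acetate | CC(C)=CCC/C(C)=C/CC/C(C)=C/CC1(CC(=O)OC)C=C(O[Si](C(C)C)(C(C)C)C(C)C)C=C(Br)C1=O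
F6 | step 3 | methyl 2-{(1S)-2-oxo-5-[(triisopropylsilyl)oxy]-1-[(2E,6E)-3,7,11-trimethyldodeca-2,6,10-trien-1-yl]cyclohexa-3,5-dien-1-yl}acetate | CC(C)=CCC/C(C)=C/CC/C(C)=C/C[C@]1(CC(=O)OC)C=C(O[Si](C(C)C)(C(C)C)C(C)C)C=CC1=O
F7 | step 3 | methyl 2-{(1S,2S)-2-hydroxy-5-[(triisopropylsilyl)oxy]-1-[(2E,6E)-3,7,11-trimethyldodeca-2,6,10-trien-1-yl]cyclohexa-3,5-dien-1-yl}acetate | CC(C)=CCC/C(C)=C/CC/C(C)=C/C[C@]1(CC(=O)OC)C=C(O[Si](C(C)C)(C(C)C)C(C)C)C=C[C@@H]1O
F8 | step 3 | methyl 2-{(1R,2S)-2-hydroxy-5-oxo-1-[(2E,6E)-3,7,11-trimethyldodeca-2,6,10-trien-1-yl]cyclohex-3-en-1-yl}acetate | CC(C)=CCC/C(C)=C/CC/C(C)=C/C[C@]1(CC(=O)OC)CC(=O)C=C[C@@H]1O
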